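This vessel holds starting material, second substrate, reagent, free catalyst and protic impurity, and the new flasks differ in which charge, if any, is fed slowly.

| flask | starting material | second substrate | reagent | protic impurity | free catalyst | remark | time |
|---|---|---|---|---|---|---|---|
| ash | 0.50 M | 2 equiv | 0.60 equiv | 0.050 M | 5 mol% | run made earlier |  |
| cedar | 0.50 M | 2 equiv | 0.60 equiv | 0.050 M | 7 mol% | run made earlier |  |
| maple | 0.50 M | 2 equiv | 0.60 equiv | 0.050 M | 11 mol% | run made earlier |  |
| birch | 0.50 M | 2 equiv | 0.60 equiv | 0.025 M | 5 mol% | run made earlier |  |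
| theta | 0.50 M (fed, over 15 h) | 2.00 equiv | 0.600 equiv | 0.0500 M | 5 mol% | all else is in the flask from the start; the feed brings no volume worth counting | 25 h |
| epsilon | 0.50 M | 2.00 equiv | 0.600 equiv | 0.0500 M | 5 mol% | everything together at the start | 25 h |
| alpha | 0.50 M | 2.00 equiv | 0.600 equiv (fed, over 15 h) | 0.0500 M | 5 mol% | all else is in the flask from the start; the feed brings no volume worth counting | 25 h |

| run | time / h | target / % | starting material / % |
|---|---|---|---|
| ash | 1.33 | 3.7 | 91.8 |
| ash | 2.00 | 5.1 | 90.1 |
| ash | 3.00 | 7.5 | 85.8 |
| ash | 5.00 | 9.2 | 81.2 |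
| ash | 10.0 | 13.6 | 76.2 |
| ash | 15.0 | 14.1 | 74.5 |
| cedar | 1.00 | 3.1 | 91.7 |
| cedar | 3.00 | 8.9 | 83.5 |
| cedar | 5.00 | 12.0 | 78.4 |
| cedar | 8.00 | 13.7 | 74.9 |
| cedar | 12.0 | 13.9 | 73.6 |
| cedar | 15.0 | 14.1 | 74.1 |
| maple | 1.33 | 6.6 | 89.0 |
| maple | 2.00 | 8.9 | 84.3 |
| maple | 3.00 | 11.3 | 79.5 |
| maple | 5.00 | 13.5 | 76.9 |
| maple | 10.0 | 14.6 | 74.6 |
| maple | 15.0 | 14.2 | 73.3 |
| birch | 1.33 | 3.5 | 93.5 |
| birch | 4.00 | 8.8 | 87.3 |
| birch | 8.00 | 12.7 | 81.4 |
| birch | 10.0 | 13.5 | 80.5 |
| birch | 15.0 | 14.3 | 78.9 |

(scatter of a reading: 0.5 percentage points)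



* the flask that comes out highest in amount of target, in percent of the starting material charged, or "all alike" when all lie within 1.5 percentage points (theta / epsilon / alpha / all alike)
* target at the end, in percent of the starting material charged, theta
* target at the end, in percent of the starting material charged, epsilon
* target at the end, in percent of the starting material charged, alpha

Ash levels off at 14.1% on a reagent charge of 0.60 equiv. I read the plateau as reagent spent, which makes 23.5% of it target. This fraction of the reagent charge that ends as target, the field's selectivity, is what I carry. Cedar reads 14.1%, maple 14.2% and birch 14.3%, so within the scatter it follows neither catalyst nor impurity. Ash loses 25.5% of its starting material, close to target plus the impurity's 10.0% of the charge, so I suppose the remaining reagent leaves with the second substrate.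

Epsilon has ash's recipe, so I place it at ash's plateau, and theta's reagent meets little starting material at first, so I expect its share below ash's. Alpha needs a bracket. Its ceiling is a share of one, 60.0% of the starting material. The starting material spared by the impurity, 90.0%, stands above that and cannot lower it. For the floor, an estimate and no strict bound, I let the share follow the starting material present and suppose that alpha's reagent works at ash's last reading, 74.5%, against ash's 85.8% at 3.00 h, which gives 12.2%. That floor lies below ash, so the bracket does not rank alpha against epsilon.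

The forecast names epsilon, with theta 4.8%, epsilon 14.3% and alpha 13%, which sits inside my bracket near the floor: “Alpha stays slightly below epsilon.”

The flasks give theta 5.34%, epsilon 14.3% and alpha 20.4%, so alpha is highest, inside the bracket and above the forecast's high end of 14.5%.

    second substrate + free catalyst ⇌ catalyst intermediate B (K = 1.50 M⁻¹, k = 0.00700 M⁻¹ s⁻¹)
    starting material + protic impurity → quenched substrate (k = 2.20 × 10⁻⁴ M⁻¹ s⁻¹)
    reagent + catalyst intermediate A → free catalyst + target (k = 0.00810 M⁻¹ s⁻¹)
    reagent + catalyst intermediate B → free catalyst + second product (k = 0.00740 M⁻¹ s⁻¹)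
    2 free catalyst ⇌ resting dimer (K = 7300 M⁻¹, k = 0.00120 M⁻¹ s⁻¹)
    starting material + free catalyst ⇌ catalyst intermediate A (K = 3.90 M⁻¹, k = 8.20 × 10⁻⁴ M⁻¹ s⁻¹)

In alpha, at the end of the feed (15.0 h), the target step runs at 0.420 of the second-product step, and alpha's share ends at 34.0% against the 23.5% read from ash. In theta, at 1.76 h, free catalyst goes to second substrate 130 times as fast as to starting material, forward steps alone, and theta's share ends at 8.89%.

The numbers in the tables are simulated for an exercise, noise included.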